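**Assumptions:** The given SMILES is taken to be (+)-neoolivil, i.e. (2R,3S,4S,5R)-2,5-bis(4-hydroxy-3-methoxyphenyl)-3,4-bis(hydroxymethyl)tetrahydrofuran (lignan numbering 7R,8S,8'S,7'R). It is C2-symmetric with all substituents trans around the ring. Numbered compounds are the skeleton building blocks, the atom-donating reagents (allyl bromide, TBDPSCl), intermediates and the target. Catalysts and non-incorporated reagents are not numbered.

## Retrosynthesis
1. Neoolivil comes from global deprotection of the C2-symmetric, all-trans 2,5-diaryl-THF. That THF is made by acid-catalysed SN1 cyclodehydration of the bis-benzylic 1,4-diol with its primary OH groups silylated. The ionised benzylic centre is reset by sterics, and the other four stereocentres are retained.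
2. The 1,4-diol comes from the tetraol, which comes from reductive removal of two Evans auxiliaries from the bis-aldol adduct.
3. The bis-aldol adduct comes from a double Evans syn-aldol of succinyl bis-[(R)-4-benzyloxazolidinone] with two equivalents of allyl-protected vanillin. This is the key step. It forms both C7–C8 bonds and sets C8/C8' by auxiliary control.
4. The THF is the only ring formed, and it closes after the acyclic C2-symmetric skeleton is assembled.

## Route

**Step 1**
Reactants: 1 (vanillin), 2 (allyl bromide)
Product: 3 (4-allyloxy-3-methoxybenzaldehyde)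
Conditions: allyl bromide, K2CO3, DMF, 25 °C
Reagents that add atoms: allyl bromide, C=CCBr
Why: Williamson O-allylation gives a phenol protecting group that survives the aldol, borohydride, silylation and acid steps and is later removed by Pd(0).

**Step 2**
Reactants: 4 ((R)-4-benzyloxazolidin-2-one, 2.1 equiv), 5 (succinyl chloride, 1 equiv)
Product: 6 (1,4-bis[(R)-4-benzyl-2-oxooxazolidin-3-yl]butane-1,4-dione)
Conditions: 4, n-BuLi, THF, –78 °C; then 5, –78 → 0 °C
Reagents that add atoms: none (both reactants are numbered)
Why: N-lithio-oxazolidinone double N-acylation gives the C2-symmetric bis-imide that carries the chiral information.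

**Step 3**
Reactants: 6, 3 (2.5 equiv)
Product: 7 (bis-Evans-syn-aldol adduct: C8/C8' acyl-form R, R; C7/C7' R, R; Ar = 4-allyloxy-3-methoxyphenyl)
Conditions: Bu2BOTf, i-Pr2NEt, CH2Cl2, –78 → 0 °C (bis-enolisation); then 3, –78 → 0 °C; then pH 7 buffer, MeOH, 30% H2O2, 0 °C
Reagents that add atoms: none (boron is removed in the oxidative work-up)
Why: Proposed new method: double bis-enolisation/aldol of a succinyl bis-imide. Each imide gives a Z-(O)-boron enolate, and each aldehyde adds through a Zimmerman–Traxler chair with the oxazolidinone dipole-opposed. The (R)-auxiliary therefore sets C8 and C8' in the same sense, which gives the C2 (R,R) diastereomer, and C7/C7' come out syn. The closest known reaction is the Evans boron syn-aldol of N-acyl oxazolidinones, here applied twice on one substrate. Any meso or other diastereomer is separated by chromatography.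

**Step 4**
Reactants: 7
Product: 8 ((2S,3S)-2,3-bis[(R)-(4-allyloxy-3-methoxyphenyl)(hydroxy)methyl]butane-1,4-diol), plus recovered 4
Conditions: LiBH4, MeOH (1 equiv per imide), THF, 0 → 23 °C
Reagents that add atoms: none
Why: Hydride reductive cleavage of the N-acyl oxazolidinones (standard for Evans aldol adducts) gives the primary alcohols. No stereocentre is touched, and the auxiliary 4 is recovered.

**Step 5**
Reactants: 8, 9 (TBDPSCl, 2.3 equiv)
Product: 10 (bis-primary TBDPS ether, with both benzylic OH groups free)
Conditions: TBDPSCl, imidazole, DMF, 0 → 23 °C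
Reagents that add atoms: TBDPSCl, CC(C)(C)[Si](Cl)(c1ccccc1)c1ccccc1
Why: The bulky silyl chloride silylates the two primary OH groups selectively over the hindered, doubly branched benzylic secondary OH groups (silylation of the less hindered alcohol). Protecting C9/C9' also stops the tetraol from closing to the furofuran or 7,9'-THF skeleton in the next step.

**Step 6**
Reactants: 10
Product: 11 ((2R,3S,4S,5R)-2,5-bis(4-allyloxy-3-methoxyphenyl)-3,4-bis(TBDPS-oxymethyl)tetrahydrofuran)
Conditions: CSA (10 mol%), CH2Cl2, 4 Å MS, 0 → 23 °C
Reagents that add atoms: none (loses H2O)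
Why: This is acid-catalysed SN1 cyclodehydration of a 1,4-diol to a THF. One p-alkoxybenzylic alcohol ionises and the other OH closes the five-membered ring. The other carbinol (which keeps its own oxygen) and C8/C8' are untouched. The new C7 centre is set with the aryl anti to the adjacent CH2OTBDPS, giving 2,3-trans. Because C8/C8' are trans, this gives the all-trans C2-symmetric ring. Either benzylic alcohol may ionise, and both paths give the same product. Re-ionisation of any cis isomer funnels it to the all-trans product.

**Step 7**
Reactants: 11
Product: 12 (bis-phenol, bis-TBDPS ether)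
Conditions: Pd(PPh3)4 (5 mol%), K2CO3, MeOH, 23 °C
Reagents that add atoms: none
Why: Pd(0) π-allyl deallylation of aryl allyl ethers, with methanol trapping the allyl group, leaves the silyl ethers and the benzylic THF C–O bonds intact.

**Step 8**
Reactants: 12
Product: 13 ((+)-neoolivil)
Conditions: TBAF, THF, 0 → 23 °C
Reagents that add atoms: none
Why: Fluoride cleavage of the primary TBDPS ethers liberates the two CH2OH groups. All four stereocentres are unaffected.

## Compound list
1 | vanillin | COc1cc(C=O)ccc1O | starting material
2 | allyl bromide | C=CCBr | starting material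
3 | 4-allyloxy-3-methoxybenzaldehyde | C=CCOc1ccc(C=O)cc1OC | intermediate
4 | (R)-4-benzyloxazolidin-2-one | O=C1N[C@H](Cc2ccccc2)CO1 | starting material (recovered in step 4)
5 | succinyl chloride | ClC(=O)CCC(=O)Cl | starting material
6 | succinyl bis-[(R)-4-benzyloxazolidinone] | O=C(CCC(=O)N1[C@H](Cc2ccccc2)COC1=O)N1[C@H](Cc2ccccc2)COC1=O | intermediate
7 | bis-aldol adduct | C=CCOc1ccc([C@H](O)[C@H](C(=O)N2[C@H](Cc3ccccc3)COC2=O)[C@@H](C(=O)N2[C@H](Cc3ccccc3)COC2=O)[C@@H](O)c4ccc(OCC=C)c(OC)c4)cc1OC | intermediate
8 | tetraol | C=CCOc1ccc([C@H](O)[C@H](CO)[C@@H](CO)[C@@H](O)c2ccc(OCC=C)c(OC)c2)cc1OC | intermediate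
9 | tert-butyldiphenylsilyl chloride | CC(C)(C)[Si](Cl)(c1ccccc1)c1ccccc1 | starting material
10 | bis-TBDPS diol | C=CCOc1ccc([C@H](O)[C@H](CO[Si](c2ccccc2)(c2ccccc2)C(C)(C)C)[C@@H](CO[Si](c2ccccc2)(c2ccccc2)C(C)(C)C)[C@@H](O)c2ccc(OCC=C)c(OC)c2)cc1OC | intermediate
11 | protected THF | C=CCOc1ccc([C@@H]2O[C@@H](c3ccc(OCC=C)c(OC)c3)[C@H](CO[Si](c4ccccc4)(c4ccccc4)C(C)(C)C)[C@H]2CO[Si](c4ccccc4)(c4ccccc4)C(C)(C)C)cc1OC | intermediate
12 | bis-phenol bis-TBDPS THF | COc1cc([C@@H]2O[C@@H](c3ccc(O)c(OC)c3)[C@H](CO[Si](c4ccccc4)(c4ccccc4)C(C)(C)C)[C@H]2CO[Si](c4ccccc4)(c4ccccc4)C(C)(C)C)ccc1O | intermediate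
13 | (+)-neoolivil | COc1cc([C@@H]2O[C@@H](c3ccc(O)c(OC)c3)[C@H](CO)[C@H]2CO)ccc1O | target

## Totals
Total steps: 8. Longest linear sequence: 7 steps, either 2→8 from 4 and 5 or 1, 3→8 via the aldehyde.

## Three steps most likely to fail
1. **Step 3 (double aldol).** The second aldol may be mismatched with the first stereocentre, the bis-enolate may be unstable, or the free β-OH may lactonise onto the neighbouring imide.
   Fallback (different approach): make the Evans acetate-aldol adduct ArCH(OTBS)CH2C(O)Xc from 3, then couple two units by oxidative enolate homodimerisation (LiHMDS, then Fe(acac)3 or CuCl2) to build C8–C8'. Carry on from the tetraol stage as before.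
2. **Step 6 (cyclodehydration).** The benzylic cation could lose a proton to give a styrene, and re-protonation could epimerise C8. The silyl-ether oxygen could instead trap the cation and give a 7,9'-THF. A cis-2,5 isomer could also form.
   Fallback (different approach): oxidise 10 to the 1,4-diketone (Dess–Martin periodinane) and close the ring by Et3SiH/TMSOTf reductive etherification, setting C7 and C7' by hydride delivery to a cyclic oxocarbenium instead of through a benzylic cation.
3. **Step 5 (selective primary silylation).** Over-silylation of the benzylic OH groups would give mixtures.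
   Fallback (different approach): protect the benzylic OH groups of 7 as TES ethers first, then reduce with LiBH4 and silylate the primary OH groups with TBDPSCl. Selective TES removal (PPTS, MeOH) then gives 10.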